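Take what the noon run has left over at its last reading: 41.6 % of its reagent charge is in no product, if each mono adduct (first product, other mono adduct, isomer) holds one reagent and the double product two. Divide the reagent spent by the substrate converted: that is the price of a conversion, read at this last reading as 1.51. It is a price of that moment, and it climbs along the noon run, for the readings at 8.00 h give 1.23.

| setting | midnight | noon | flask |
|---|---|---|---|
| substrate | 0.17 M | 0.25 M | 0.33 M |
| reagent | 0.347 M | 0.347 M | 0.347 M |
| remark | run made earlier | run made earlier |  |
| time |  |  | 2.0 d |

| run | time / h | other mono adduct / % | first product / % | isomer of the product / % | substrate / % | double product / % |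
|---|---|---|---|---|---|---|
| midnight | 8.00 | 3.2 | 16.2 | 0.3 | 67.0 | 7.8 |
| midnight | 15.0 | 1.6 | 19.4 | 0.8 | 54.8 | 14.7 |
| midnight | 20.0 | 2.1 | 19.2 | 2.6 | 45.5 | 22.7 |
| midnight | 30.0 | 5.7 | 17.1 | 1.1 | 37.0 | 34.0 |
| noon | 8.00 | 3.2 | 16.4 | 0 | 66.8 | 5.7 |
| noon | 15.0 | 3.5 | 19.4 | 1.3 | 52.7 | 12.0 |
| noon | 20.0 | 2.0 | 18.9 | 1.9 | 49.4 | 19.1 |
| noon | 30.0 | 3.1 | 20.0 | 3.2 | 39.8 | 27.4 |

(scatter of a reading: 1 percentage point)

- a reading or a percentage of first product counts all its forms, free or not
- a reading or a percentage of substrate is of its free form alone

* the largest share of what was charged as substrate, at 2.0 d belongs to (double product / substrate / other mono adduct / isomer of the product / first product)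
* the largest share itself, whichever of these holds it, in percent of the substrate charged

Now you can keep the flask's ledger as my own reckoning. It opens with 1.05 reagent per substrate, less than the price, so reagent is the limiting reagent. Spending comes first: the noon loss, taken as first-order, is 0.0293 h⁻¹, and scaled by the substrate charge it spends 84.3 % of the reagent by 2.0 d. At the price of the last noon reading, which I carry over to the flask as an assumption, that buys 58.7 % of the substrate, and the price less one gives the part of it that is double product, 30.0 %. The noon balance falls short by 6.50 %, which I book as unread substrate, so free substrate closes at 34.8 %, ahead of double product.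

The forecast also names substrate, but at 43 %, holding that “Each converted substrate uses about 2 reagent on average”; my price is lower.

The flask gives substrate at 37.1 %, with double product at 28.5 %.

    substrate + reagent → first product (k = 0.110 M⁻¹ h⁻¹)
    substrate + reagent → other mono adduct (k = 0.0130 M⁻¹ h⁻¹)
    reagent + other mono adduct → double product (k = 0.0930 M⁻¹ h⁻¹)
    reagent + first product → double product (k = 0.430 M⁻¹ h⁻¹)
    reagent ⇌ dormant form (K = 1.20, k = 0.00250 h⁻¹)
    substrate + first product ⇌ idle adduct, settled at all times (K = 6.10 M⁻¹)
    first product ⇌ isomer of the product (K = 0.350, k = 0.00650 h⁻¹)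

The flask's books close with 78.9 % of the reagent in products, 16.1 % unbound and 5.02 % in dormant form, at a price of 1.52. The neighbouring flask, charged with 0.59 M of reagent, has 1.79 reagent per substrate and pays 1.76. Its 73.7 % of reagent spent buys 74.8 % of the substrate. The price less one of that is double product, 57.0 %, the largest share, against 21.5 % of substrate.

The numbers in the tables were generated by integration with made-up constants; noise was put on by code.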